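## Structural features

The target is a 3-acyloxyflavanone: a chroman-4-one whose benzo ring A carries free hydroxyls at C5 and C7, and whose pyranone ring C carries an unsubstituted phenyl (ring B) at C2 and the oxygen of a 2-methylbutanoate ester at C3. C2 and C3 are neighbouring stereocentres, both R, with phenyl and ester oxygen trans on ring C. The third stereocentre, also R, is the α-carbon of the acyl chain and is insulated from the ring by the ester link. C3–H lies between the C4 ketone and C2 and is enolisable; base can open ring C from the enolate by expelling the O1 phenoxide, which would erase C2, and base can also move or cleave the ester or epimerise the acyl α-carbon. The phloroglucinol-type ring A is nucleophilic and easily oxidised, so it stays masked until the end. The real difficulty is the absolute configuration of the C2/C3 pair, because nothing else in rings A to C is stereogenic and the side-chain centre, which can be bought, is too remote to steer it. The key step exploits the cis relation of C2–H and C3–O on ring C, which is the signature of a suprafacial H–B addition across C2=C3 of a 2-phenyl-4H-chromene; that bond is both an enol ether of O1 and a styrene of ring B, so both effects send boron to C3. The C4 methylene left behind is activated by O5 and O7 of ring A, which later allows hydride abstraction there to install the ketone.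

## Logic of the disconnections

14 ⇒ 13. The phenols at O5 and O7 are capped as benzyl ethers (two O–CH2Ph bonds). Free phenols would not survive borane, quinone or periodinane chemistry, and with the caps every intermediate is a neutral, chromatographable compound. The forward step must therefore be a neutral hydrogenolysis that spares the C4 ketone, the benzylic C2–O1 bond and the ester.

13 ⇒ 12 ⇒ 11. The C4=O bond is removed in two stages, first to C4–OH (12), then to C4–H2 (11). The ketone is what makes C3–H acidic and ring C base-labile, so it is introduced as late as possible; 11 has no enolisable stereocentre. The forward oxidant must abstract hydride from C4 and not from a benzyl ether methylene, the acyl group must stay on O3, and the second oxidation must be non-basic.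

11 ⇒ 9 + 10. The acyl C–O3 bond is cut. This detaches the side-chain stereocentre, which comes ready-made in 10, and leaves 9 with only the two ring stereocentres. The forward acylation must reach a hindered secondary alcohol without enolising 10.

9 ⇒ 7 (through 8). The C3–O bond and the C2–H bond are cut together, because their cis relation is exactly what a syn addition of H–B delivers. Both stereocentres vanish and 7 is flat and achiral. The forward step must place boron only at C3 and on one face only, which an achiral substrate can get only from a chiral reagent. The benzyl ethers are kept because they tolerate borane, alkaline peroxide and the later oxidants.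

7 ⇒ 5 (through 6). The O1–C2 enol ether bond is cut, revealing a phenol and an aryl ketone. Ring C is opened to an acyclic chain. The forward dehydration has to be mild enough for the acid- and air-sensitive 7 to survive, so 7 is made with a weak acid and used at once.

5 ⇒ 4. No skeletal bond is cut; two hydrogens are removed from the future C3–C4 to expose an enone, the retron of an aldol condensation. The forward step must saturate the C=C bond without touching benzyl ethers or the aryl ketone.

4 ⇒ 2 + 3. The enone C=C bond (future C3–C4) is cut. This gives a non-enolisable aldehyde and a commercial methyl ketone. The free ortho phenoxide deactivates the aldehyde, so the forward condensation needs strong base and time, and the work-up must stay only weakly acidic.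

2 ⇒ 1. Two O–CH2Ph bonds, at the para and at one ortho oxygen, are cut. 1 is commercial, and the remaining ortho hydroxyl is the one needed later for ring closure. The forward alkylation must stop at the dialkyl stage and leave the chelated hydroxyl free.

## Other disconnections considered

Alternative 1: The cut is the C2–C3 bond of ring C in the hydroxy ketone A1, leading back to the ring-contracted α-hydroxy aldehyde A2.
- Forward step: Sc(OTf)3 (trivalent scandium) would bind the hydroxyl and formyl oxygens of A2. C2 would then migrate with its bonding pair from the carbinol carbon to the formyl carbon (α-ketol rearrangement), so the carbinol carbon becomes the C4 ketone and the former formyl carbon becomes C3–OH.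
- In favour: ketone and hydroxyl arrive at the correct oxidation level in the ring-forming step. From A1 only esterification with 10 and debenzylation remain, two steps against four after the chosen key step, which is better than the chosen plan. The migrating carbon should keep its configuration.
- Against: C2 must already be stereogenic in A2, and an enantiopure dihydrobenzofuranol with a quaternary carbinol and a formyl group is a multistep asymmetric problem of its own. The electron-rich aryl carbon on the carbinol is a competing migrating group, which would transpose the carbonyl. C3 would be set only by the face of the formyl group and by equilibration to trans, and a Lewis acid that enolises C3 can also open ring C.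
- Comparison: on structure the two plans are equal, since both reach a benzyl-protected trans flavanoid. On mechanism the hydroboration has unambiguous regiochemistry and creates both centres in one concerted event, whereas here C2 is imported and C3 is relayed. On step economy Alternative 1 is shorter after the key step and longer before it.

Alternative 2: The cut is the C2–H and C3–H bonds of A3, leading back to the flavonol ester A4.
- Forward step: a ligated copper hydride from Cu(OAc)2, DTBM-SEGPHOS and diethoxymethylsilane would deliver hydride to C2, and the resulting enolate would be protonated at C3.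
- In favour: skeleton, ketone and ester are all in place before the stereocentres are made, so one debenzylation follows. This is the shortest endgame of the four plans and better than the chosen one. The chiral source is catalytic, against a stoichiometric terpene borane, which is also better. A4 should be reachable by robust flavone chemistry.
- Against: C2=C3 of A4 is tetrasubstituted, part of a vinylogous ester through O1 and burdened with an α-acyloxy group, so it is a poor and hindered acceptor. The chelated 5-hydroxyl consumes hydride. The enolate carries the O1 phenoxide in the β position, so ring opening threatens, as do acyl transfer to the enolate oxygen and 1,2-reduction. C3 is fixed by protonation and not by the catalyst.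
- Comparison: on structure the plans are equal in using a precursor with a planar core. On mechanism the syn hydroboration is the more secure, because both centres come from one stereospecific addition. On step economy Alternative 2 is better.

Alternative 3: The cut is the C3–C4 bond of the cis-diol A5, leading back to the dialdehyde A6.
- Forward step: SmI2 (divalent samarium) would reduce one formyl group to a ketyl, which adds to the other carbonyl within a samarium-bridged arrangement. This closes ring C as the 3,4-cis diol.
- In favour: ring C and both oxygens at C3 and C4 form in one step, so no hydride abstraction at C4 is needed. After A5, a selective benzylic oxidation, esterification with 10 and debenzylation would finish the synthesis, which is equal to or one step shorter than the chosen endgame. The O1–C2 ether bond can be made by plain substitution.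
- Against: C2 must be carried as a centre that is benzylic, α to oxygen and α to a formyl group, so A6 is prone to racemise before and during the coupling. The trans relation of C2 and C3 rests on substrate control from that one labile centre. An α-aryloxy carbonyl can lose its aryloxide under SmI2. The two hydroxyls of A5 must be differentiated afterwards.
- Comparison: on structure it is more convergent, as it builds ring C and does not edit a preformed one. On mechanism the stereochemical information rests on a fragile centre, whereas the chosen plan creates C2 and C3 together under reagent control. On step economy the two are about equal.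

Key step: step 5

Assumption: the facial preference of monoisopinocampheylborane established for 1-arylcycloalkenes is taken to hold for the 2-aryl-4H-chromene, so the borane derived from (+)-α-pinene is chosen for the (2R,3S) alcohol; enantiopure (R)-2-methylbutanoic acid is taken as purchasable.

Remark: C3 is S in 9, 11 and 12 and R in 13 and 14 only because C4 gains CIP priority on becoming a carbonyl; no inversion occurs.

## Route

Step 1
Reactants: 1 2,4,6-trihydroxybenzaldehyde
Product: 2 2,4-bis(benzyloxy)-6-hydroxybenzaldehyde
Conditions: BnBr (2.05 equiv), K2CO3 (2.2 equiv), DMF, 0 °C to rt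
Reagents that add atoms: benzyl bromide, BrCc1ccccc1
Why: Williamson etherification; the para hydroxyl is the most acidic and one ortho hydroxyl follows, while the last ortho hydroxyl is locked in a hydrogen bond to the formyl oxygen and should stay free.

Step 2
Reactants: 2 2,4-bis(benzyloxy)-6-hydroxybenzaldehyde, 3 acetophenone
Product: 4 (E)-3-[2,4-bis(benzyloxy)-6-hydroxyphenyl]-1-phenylprop-2-en-1-one
Conditions: KOH (50% aq.), EtOH, rt; then cold dilute AcOH to pH 6
Reagents that add atoms: none
Why: Claisen–Schmidt condensation; the acetophenone enolate adds to the non-enolisable aldehyde and E1cB dehydration gives the E-enone. The weakly acidic quench avoids closure to the benzopyrylium ion.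

Step 3
Reactants: 4 (E)-3-[2,4-bis(benzyloxy)-6-hydroxyphenyl]-1-phenylprop-2-en-1-one
Product: 5 3-[2,4-bis(benzyloxy)-6-hydroxyphenyl]-1-phenylpropan-1-one
Conditions: H2 (1 atm), 10% Pd/C, Ph2S (cat.), EtOAc, rt
Reagents that add atoms: none
Why: Chemoselective catalytic hydrogenation of the conjugated C=C bond; the sulfide-moderated palladium catalyst should leave aryl benzyl ethers and the aryl ketone untouched.

Step 4
Reactants: 5 3-[2,4-bis(benzyloxy)-6-hydroxyphenyl]-1-phenylpropan-1-one
Product: 7 5,7-bis(benzyloxy)-2-phenyl-4H-chromene, via 5,7-bis(benzyloxy)-2-phenylchroman-2-ol 6 (not isolated)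
Conditions: PPTS (cat.), toluene, 4 Å MS, 90 °C, argon; Et3N quench, filtration through basic alumina, used at once
Reagents that add atoms: none
Why: Acid-catalysed cyclodehydration; the phenol adds to the ketone (6-exo-trig) to give hemiketal 6, and ionisation at C2 followed by loss of a C3 proton can only give the C2=C3 enol ether. Water removal drives the equilibrium, and the weak acid, inert gas and basic quench protect the sensitive product.

Step 5
Reactants: 7 5,7-bis(benzyloxy)-2-phenyl-4H-chromene
Product: 9 (2R,3S)-5,7-bis(benzyloxy)-2-phenylchroman-3-ol, via chroman-3-yl(isopinocampheyl)borane 8 (not isolated)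
Conditions: IpcBH2 of (+)-α-pinene origin (1.2 equiv; freed from (IpcBH2)2·TMEDA with BF3·OEt2 in THF, TMEDA·2BF3 filtered off), THF, −25 °C; then 3 M NaOH, 30% H2O2, 0 °C to rt
Reagents that add atoms: hydrogen peroxide, OO (oxygen at C3 of 9); monoisopinocampheylborane from (+)-α-pinene, C[C@H]1[C@H](B)C[C@@H]2C[C@H]1C2(C)C (boron and isopinocampheyl group of 8)
Why: Reagent-controlled asymmetric hydroboration–oxidation: the B–H bond adds suprafacially across C2=C3 through a four-centre transition state, hydrogen to C2 and boron to C3, because donation from O1 and from ring B both place the developing positive charge on C2 and leave C3 as the less hindered terminus, giving 8. The closest known reactions are the hydroboration of 1-arylcycloalkenes with monoisopinocampheylborane, of cyclic enol ethers with isopinocampheylboranes, and of flav-2-enes with achiral boranes to 2,3-trans-flavan-3-ols. No ring is closed. The relative configuration of the two new stereocentres follows from syn addition to a ring alkene: hydrogen at C2 and boron at C3 enter on one face, so phenyl and boron end up trans. The absolute configuration is set by the isopinocampheyl group on boron, which for trisubstituted aryl alkenes is expected to give the S carbinol centre when the borane comes from (+)-α-pinene, here C3 S and therefore C2 R. Alkaline H2O2 then turns C3–B into C3–OH by migration of C3 from boron to oxygen with retention. The step needs regio-, diastereo- and enantioselectivity: the first two are secured by the substrate (enol ether and styrene polarisation, cyclic alkene) and the third by the reagent alone, since 7 is planar and achiral. Low temperature, absence of BF3 and prompt oxidation are meant to keep the β-aryloxy borane 8 from ring-opening elimination.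

Step 6
Reactants: 9 (2R,3S)-5,7-bis(benzyloxy)-2-phenylchroman-3-ol, 10 (R)-2-methylbutanoic acid
Product: 11 (2R,3S)-5,7-bis(benzyloxy)-2-phenylchroman-3-yl (2R)-2-methylbutanoate
Conditions: DCC (1.2 equiv), DMAP (0.1 equiv), CH2Cl2, 0 °C to rt
Reagents that add atoms: none
Why: Steglich esterification; the acid is activated as the O-acylisourea and acylpyridinium and transferred to O3 without breaking any bond at C2 or C3. A simple α-alkyl acid should not enolise under these mild conditions, so the side-chain centre is kept.

Step 7
Reactants: 11 (2R,3S)-5,7-bis(benzyloxy)-2-phenylchroman-3-yl (2R)-2-methylbutanoate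
Product: 12 (2R,3S)-5,7-bis(benzyloxy)-4-hydroxy-2-phenylchroman-3-yl (2R)-2-methylbutanoate (C4 epimers)
Conditions: DDQ (2 equiv), CH2Cl2/H2O (10:1), rt
Reagents that add atoms: water, O
Why: Benzylic oxidative functionalisation known for protected flavan-3-ols; DDQ abstracts hydride from C4 to give a cation stabilised by O5 and O7, which water captures. The configuration at C4 is irrelevant because the centre is oxidised in step 8, and the benzyl ether methylenes are far less hydridic than C4–H.

Step 8
Reactants: 12 (2R,3S)-5,7-bis(benzyloxy)-4-hydroxy-2-phenylchroman-3-yl (2R)-2-methylbutanoate (C4 epimers)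
Product: 13 (2R,3R)-5,7-bis(benzyloxy)-4-oxo-2-phenylchroman-3-yl (2R)-2-methylbutanoate
Conditions: Dess–Martin periodinane (1.3 equiv), CH2Cl2, 0 °C to rt
Reagents that add atoms: none
Why: Dess–Martin oxidation of the secondary benzylic alcohol; the neutral, non-enolising conditions should leave the now α-acyloxy C3 centre, ring C and the ester untouched, and both C4 epimers converge on one ketone.

Step 9
Reactants: 13 (2R,3R)-5,7-bis(benzyloxy)-4-oxo-2-phenylchroman-3-yl (2R)-2-methylbutanoate
Product: 14 (2R,3R)-5,7-dihydroxy-4-oxo-2-phenylchroman-3-yl (2R)-2-methylbutanoate
Conditions: H2 (1 atm), 10% Pd/C, EtOAc, rt, stopped at full conversion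
Reagents that add atoms: none
Why: Hydrogenolysis of the two aryl benzyl ethers under neutral conditions; the ketone is a deactivated, ring A-conjugated carbonyl and the cyclic C2–O1 ether is hindered, so both should react much more slowly than the ArO–CH2Ph bonds. No base is present that could epimerise C3 or open ring C.

## Compound list

1 | 2,4,6-trihydroxybenzaldehyde | O=Cc1c(O)cc(O)cc1O | starting material
2 | 2,4-bis(benzyloxy)-6-hydroxybenzaldehyde | O=Cc1c(O)cc(OCc2ccccc2)cc1OCc1ccccc1 | intermediate
3 | acetophenone | CC(=O)c1ccccc1 | starting material
4 | (E)-3-[2,4-bis(benzyloxy)-6-hydroxyphenyl]-1-phenylprop-2-en-1-one | O=C(/C=C/c1c(O)cc(OCc2ccccc2)cc1OCc1ccccc1)c1ccccc1 | intermediate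
5 | 3-[2,4-bis(benzyloxy)-6-hydroxyphenyl]-1-phenylpropan-1-one | O=C(CCc1c(O)cc(OCc2ccccc2)cc1OCc1ccccc1)c1ccccc1 | intermediate
6 | 5,7-bis(benzyloxy)-2-phenylchroman-2-ol (racemic hemiketal, not isolated) | OC1(c2ccccc2)CCc2c(OCc3ccccc3)cc(OCc3ccccc3)cc2O1 | intermediate
7 | 5,7-bis(benzyloxy)-2-phenyl-4H-chromene | c1ccccc1C1=CCc2c(OCc3ccccc3)cc(OCc3ccccc3)cc2O1 | intermediate
8 | [2,3-trans-5,7-bis(benzyloxy)-2-phenylchroman-3-yl](isopinocampheyl)borane, ring centres arranged as in 9, isopinocampheyl from (+)-α-pinene (not isolated) | C[C@H]1[C@H](B[C@H]3Cc4c(OCc5ccccc5)cc(OCc5ccccc5)cc4O[C@@H]3c3ccccc3)C[C@@H]2C[C@H]1C2(C)C | intermediate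
9 | (2R,3S)-5,7-bis(benzyloxy)-2-phenylchroman-3-ol | O[C@H]1Cc2c(OCc3ccccc3)cc(OCc3ccccc3)cc2O[C@@H]1c1ccccc1 | intermediate
10 | (R)-2-methylbutanoic acid | CC[C@@H](C)C(=O)O | starting material
11 | (2R,3S)-5,7-bis(benzyloxy)-2-phenylchroman-3-yl (2R)-2-methylbutanoate | CC[C@@H](C)C(=O)O[C@H]1Cc2c(OCc3ccccc3)cc(OCc3ccccc3)cc2O[C@@H]1c1ccccc1 | intermediate
12 | (2R,3S)-5,7-bis(benzyloxy)-4-hydroxy-2-phenylchroman-3-yl (2R)-2-methylbutanoate, C4 epimers | CC[C@@H](C)C(=O)O[C@H]1C(O)c2c(OCc3ccccc3)cc(OCc3ccccc3)cc2O[C@@H]1c1ccccc1 | intermediate
13 | (2R,3R)-5,7-bis(benzyloxy)-4-oxo-2-phenylchroman-3-yl (2R)-2-methylbutanoate | CC[C@@H](C)C(=O)O[C@H]1C(=O)c2c(OCc3ccccc3)cc(OCc3ccccc3)cc2O[C@@H]1c1ccccc1 | intermediate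
14 | (2R,3R)-5,7-dihydroxy-4-oxo-2-phenylchroman-3-yl (2R)-2-methylbutanoate | CC[C@@H](C)C(=O)O[C@H]1C(=O)c2c(O)cc(O)cc2O[C@@H]1c1ccccc1 | target

## Step count and risk

Total step count: 9. Longest linear sequence: 9 steps (1 to 14); 3 enters at step 2 and 10 at step 6.

Least certain steps, most uncertain first:

Step 5 (key step). The isopinocampheyl group may discriminate poorly between the faces of a flattened, benzo-fused enol ether whose C2 substituents differ from those of the carbocyclic models. The hindered borane may also add slowly at low temperature. The β-aryloxy borane 8 may undergo ring-opening elimination, since boron at C3 can lie anti to the C2–O1 bond and the leaving group is a phenoxide. Fallback, from 7 back to 11: hydroborate 7 with achiral BH3·THF and oxidise with NaOH/H2O2, which gives the racemic trans alcohol, that is 9 together with (2S,3R)-5,7-bis(benzyloxy)-2-phenylchroman-3-ol F1. Esterify the mixture with 10 under the conditions of step 6 and separate the two diastereomeric esters by chromatography or crystallisation, 11 from (2S,3R)-5,7-bis(benzyloxy)-2-phenylchroman-3-yl (2R)-2-methylbutanoate F2. The stereochemical task moves from reagent control to a resolution by the acid the target needs anyway, at the cost of half the material and no extra step.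

Step 4. The electron-rich chromene may degrade in the acid that forms it: reprotonation at C3 regenerates the C2 oxocarbenium ion, which opens the way to intermolecular hydride transfer (disproportionation), air oxidation to the benzopyrylium ion, or reversion on aqueous work-up. Fallback, from 5 back to 7: convert 5 with HC(OMe)3, MeOH and PPTS at rt into the storable mixed ketal 5,7-bis(benzyloxy)-2-methoxy-2-phenylchromane F3. Then eliminate methanol under buffered aprotic conditions (TMSOTf, i-Pr2NEt, CH2Cl2, −20 °C; ketal to enol ether conversion), so that 7 never meets a protic acid.

Step 7. The C4 cation forms next to the ester, so the acyl group may bridge to it and end up on O4; DDQ may also attack benzyl ether methylenes, or conversion may stall. Fallback, from 9 back to 13: oxidise C4 before the acyl group is present. DDQ in CH2Cl2/H2O should take 9 to (2R,3S)-5,7-bis(benzyloxy)-2-phenylchromane-3,4-diol F4 (C4 epimers). MnO2 in CH2Cl2 should oxidise only the aryl carbinol at C4 to (2R,3R)-5,7-bis(benzyloxy)-3-hydroxy-2-phenylchroman-4-one F5, the same compound as A1. Steglich esterification of its 3-hydroxyl with 10 (DCC, cat. DMAP, 0 °C) then gives 13 in the same number of steps.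

Step 3. Hydrogenation may partly cleave the benzyl ethers or over-reduce the aryl ketone, and 4 may close to the benzopyrylium ion under light or traces of acid. Fallback, from 4 back to 7, bypassing 5 and step 4: use that closure on purpose. HBF4·OEt2 in AcOH/Et2O should give 5,7-bis(benzyloxy)-2-phenylchromenylium tetrafluoroborate F6. A soft hydride donor (Hantzsch ester, NaHCO3, CH2Cl2, 0 °C) is then expected to add at C4, the softer terminus of the cation, and give 7 directly. Competing hydride delivery to C2 is the point to watch.

Step 1. Alkylation may run past or stop short of the dialkyl stage, and the phloroglucinol nucleus may be benzylated on carbon. Fallback, from 1 back to 2: benzylate exhaustively (excess BnBr, K2CO3, DMF, 60 °C) to 2,4,6-tris(benzyloxy)benzaldehyde F7. Then remove one ortho benzyl group by chelation-directed cleavage with MgBr2·OEt2 (toluene/Et2O, reflux); magnesium held between the formyl oxygen and an ortho ether oxygen activates only that O–CH2Ph bond towards bromide.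

## Further compounds

F1 | step 5 | (2S,3R)-5,7-bis(benzyloxy)-2-phenylchroman-3-ol | O[C@@H]1Cc2c(OCc3ccccc3)cc(OCc3ccccc3)cc2O[C@H]1c1ccccc1
F2 | step 5 | (2S,3R)-5,7-bis(benzyloxy)-2-phenylchroman-3-yl (2R)-2-methylbutanoate | CC[C@@H](C)C(=O)O[C@@H]1Cc2c(OCc3ccccc3)cc(OCc3ccccc3)cc2O[C@H]1c1ccccc1
F3 | step 4 | 5,7-bis(benzyloxy)-2-methoxy-2-phenylchromane (racemic) | COC1(c2ccccc2)CCc2c(OCc3ccccc3)cc(OCc3ccccc3)cc2O1
F4 | step 7 | (2R,3S)-5,7-bis(benzyloxy)-2-phenylchromane-3,4-diol (C4 epimers) | O[C@H]1C(O)c2c(OCc3ccccc3)cc(OCc3ccccc3)cc2O[C@@H]1c1ccccc1
F5 | step 7 | (2R,3R)-5,7-bis(benzyloxy)-3-hydroxy-2-phenylchroman-4-one | O[C@H]1C(=O)c2c(OCc3ccccc3)cc(OCc3ccccc3)cc2O[C@@H]1c1ccccc1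
F6 | step 3 | 5,7-bis(benzyloxy)-2-phenylchromenylium tetrafluoroborate | [o+]1c(-c2ccccc2)ccc2c(OCc3ccccc3)cc(OCc3ccccc3)cc12.F[B-](F)(F)F
F7 | step 1 | 2,4,6-tris(benzyloxy)benzaldehyde | O=Cc1c(OCc2ccccc2)cc(OCc2ccccc2)cc1OCc1ccccc1
A1 | alternative 1 | (2R,3R)-5,7-bis(benzyloxy)-3-hydroxy-2-phenylchroman-4-one | O[C@H]1C(=O)c2c(OCc3ccccc3)cc(OCc3ccccc3)cc2O[C@@H]1c1ccccc1
A2 | alternative 1 | (2R)-4,6-bis(benzyloxy)-3-hydroxy-2-phenyl-2,3-dihydro-1-benzofuran-3-carbaldehyde (either C3 epimer) | O=CC1(O)c2c(OCc3ccccc3)cc(OCc3ccccc3)cc2O[C@@H]1c1ccccc1
A3 | alternative 2 | (2R,3R)-7-(benzyloxy)-5-hydroxy-4-oxo-2-phenylchroman-3-yl (2R)-2-methylbutanoate | CC[C@@H](C)C(=O)O[C@H]1C(=O)c2c(O)cc(OCc3ccccc3)cc2O[C@@H]1c1ccccc1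
A4 | alternative 2 | 7-(benzyloxy)-5-hydroxy-4-oxo-2-phenyl-4H-chromen-3-yl (2R)-2-methylbutanoate | CC[C@@H](C)C(=O)OC1=C(c2ccccc2)Oc2cc(OCc3ccccc3)cc(O)c2C1=O
A5 | alternative 3 | (2R,3S,4S)-5,7-bis(benzyloxy)-2-phenylchromane-3,4-diol (2,3-trans, 3,4-cis) | O[C@H]1[C@@H](O)c2c(OCc3ccccc3)cc(OCc3ccccc3)cc2O[C@@H]1c1ccccc1
A6 | alternative 3 | (2R)-2-[3,5-bis(benzyloxy)-2-formylphenoxy]-2-phenylacetaldehyde | O=C[C@H](Oc1cc(OCc2ccccc2)cc(OCc2ccccc2)c1C=O)c1ccccc1
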